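**Retrosynthetic overview**

1. Feature: the target oxolane (O1, C2H2, C3, C4, C5) has the C3 side chain cis to the C4 methyl and the C5 aryl trans to methyl. Counting the exocyclic carbinol carbon (Cα) as a ring atom between C3 and C4 gives an oxane whose four substituents are all equatorial.
2. Key disconnections: Cα–aryl (aryl Grignard addition to the 3-formyl oxolane) and oxolane C3–C4 (1,2-shift in a 4-hydroxy-5-triflyloxy oxane that expels Cα as the formyl group), both carried out in one flask.
3. The hydroxy triflate comes from a trans-2-aryl-3-methyl-dihydropyran-4-one by Luche reduction, silylation, glycal hydroboration, triflation and desilylation.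
4. The pyranone comes from veratraldehyde and a siloxydiene by catalytic asymmetric hetero-Diels–Alder reaction, then C3 methylation.
5. Ring order: the six-membered oxygen ring first (step 1), contracted to the oxolane last (step 9); both arene rings are bought.

Key step: step 9

Locants used for all six-membered intermediates: O1, C2 (aryl), C3 (methyl), C4, C5, C6H2. Oxane C2, C3, C5 and C6 become oxolane C5, C4, C3 and C2; oxane C4 becomes Cα.

Assumption: the titanium catalyst made from (S)-BINOL is taken to direct the diene to the Si face of veratraldehyde, giving the (S)-pyranone; if the sense proves opposite, (R)-BINOL is used and nothing else changes.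

**Route**

Step 1
Reactants: 1 veratraldehyde; 2 (E)-1-methoxy-3-(trimethylsilyloxy)buta-1,3-diene
Product: 4 (S)-2-(3,4-dimethoxyphenyl)-2,3-dihydro-4H-pyran-4-one, via silyl aldol adduct 3 (not isolated)
Conditions: Ti(OiPr)4 (10 mol%), (S)-BINOL (20 mol%), 4 Å MS, Et2O, −20 °C; then TFA, CH2Cl2, 0 °C, short contact
Reagents that add atoms: none
Why: Catalytic asymmetric hetero-Diels–Alder reaction in its Mukaiyama aldol–cyclisation form: the catalyst should deliver the diene terminus to the Si face of the aldehyde, fixing C2 as S, and TFA closes the ring by oxa-Michael addition with loss of methanol and the silyl group.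

Step 2
Reactants: 4 (S)-2-(3,4-dimethoxyphenyl)-2,3-dihydro-4H-pyran-4-one
Product: 6 (2S,3R)-2-(3,4-dimethoxyphenyl)-3-methyl-2,3-dihydro-4H-pyran-4-one, via lithium enolate 5 (not isolated)
Conditions: LiN(iPr)2 (1.05 equiv), THF, −78 °C; MeI, −78 → −40 °C; sat. aq NH4Cl
Reagents that add atoms: iodomethane, CI
Why: Kinetic enolate alkylation at C3, the only enolisable position: iodomethane should approach the face away from the C2 aryl group to give the 2,3-trans isomer, which is also the more stable one, and the low temperature restrains β-elimination of the ring oxygen.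

Step 3
Reactants: 6 (2S,3R)-2-(3,4-dimethoxyphenyl)-3-methyl-2,3-dihydro-4H-pyran-4-one
Product: 7 (2S,3S,4R)-2-(3,4-dimethoxyphenyl)-3-methyl-3,4-dihydro-2H-pyran-4-ol
Conditions: NaBH4, CeCl3·7H2O, MeOH, −78 → −40 °C; aq NaHCO3
Reagents that add atoms: none
Why: Luche 1,2-reduction: axial hydride delivery to the half-chair with aryl and methyl pseudo-equatorial should give the pseudo-equatorial C4 alcohol, trans to methyl and cis to aryl.

Step 4
Reactants: 7 (2S,3S,4R)-2-(3,4-dimethoxyphenyl)-3-methyl-3,4-dihydro-2H-pyran-4-ol
Product: 8 (2S,3R,4R)-4-(tert-butyldimethylsilyloxy)-2-(3,4-dimethoxyphenyl)-3-methyl-3,4-dihydro-2H-pyran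
Conditions: TBSCl, imidazole, DMF, rt
Reagents that add atoms: tert-butyldimethylsilyl chloride, CC(C)(C)[Si](C)(C)Cl
Why: Silyl ether formation under imidazole buffering, which spares the acid-labile glycal; the group marks O4 so that the oxygen introduced next at C5 is the only free hydroxyl.

Step 5
Reactants: 8 (2S,3R,4R)-4-(tert-butyldimethylsilyloxy)-2-(3,4-dimethoxyphenyl)-3-methyl-3,4-dihydro-2H-pyran
Product: 10 (2S,3R,4S,5S)-4-(tert-butyldimethylsilyloxy)-2-(3,4-dimethoxyphenyl)-3-methyloxan-5-ol, via C5 alkylborane 9 (not isolated)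
Conditions: BH3·THF, THF, 0 °C → rt; then NaBO3·4H2O, H2O, rt
Reagents that add atoms: sodium perborate (used as NaBO3·4H2O), [Na+].[Na+].O[B-]1(O)OO[B-](O)(O)OO1
Why: Hydroboration–oxidation of a glycal-type enol ether: boron adds to C5, the carbon β to the ring oxygen, syn and on the face away from the C4 silyloxy group as in glucal hydroborations, and oxidation with retention gives the equatorial C5 alcohol, the weakly basic perborate limiting 1,2-silyl migration.

Step 6
Reactants: 10 (2S,3R,4S,5S)-4-(tert-butyldimethylsilyloxy)-2-(3,4-dimethoxyphenyl)-3-methyloxan-5-ol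
Product: 11 (2S,3R,4S,5S)-4-(tert-butyldimethylsilyloxy)-2-(3,4-dimethoxyphenyl)-3-methyloxan-5-yl trifluoromethanesulfonate
Conditions: Tf2O, pyridine, CH2Cl2, −30 → 0 °C
Reagents that add atoms: trifluoromethanesulfonic anhydride, O=S(=O)(OS(=O)(=O)C(F)(F)F)C(F)(F)F
Why: O-sulfonylation with retention at C5; the equatorial triflate has no antiperiplanar hydrogen, which disfavours elimination, and the two β-oxygen atoms slow substitution, so the ester should be isolable.

Step 7
Reactants: 11 (2S,3R,4S,5S)-4-(tert-butyldimethylsilyloxy)-2-(3,4-dimethoxyphenyl)-3-methyloxan-5-yl trifluoromethanesulfonate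
Product: 12 (2S,3S,4S,5S)-2-(3,4-dimethoxyphenyl)-4-hydroxy-3-methyloxan-5-yl trifluoromethanesulfonate
Conditions: 48% aq HF, MeCN, 0 °C, polypropylene vessel; cold aq NaHCO3; used at once
Reagents that add atoms: none
Why: Acidic fluoride desilylation: HF is non-basic and weakly nucleophilic, so the alkoxide that would trigger the shift is never formed and the deactivated secondary triflate and the benzylic ring ether should survive.

Step 8
Reactants: 13 4-bromoveratrole
Product: 14 3,4-dimethoxyphenylmagnesium bromide (titrated THF solution)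
Conditions: Mg turnings, I2 (cat.), THF, 40 °C
Reagents that add atoms: magnesium, [Mg]
Why: Grignard formation by insertion of magnesium into the aryl–bromine bond.

Step 9
Reactants: 12 (2S,3S,4S,5S)-2-(3,4-dimethoxyphenyl)-4-hydroxy-3-methyloxan-5-yl trifluoromethanesulfonate; 14 3,4-dimethoxyphenylmagnesium bromide
Product: 18 (R)-(3,4-dimethoxyphenyl)[(3R,4S,5S)-5-(3,4-dimethoxyphenyl)-4-methyloxolan-3-yl]methanol (the target), via bromomagnesium alkoxide 15 (not isolated), via formyl oxolane 16 (not isolated), via bromomagnesium carbinolate 17 (not isolated)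
Conditions: 14 (3.0 equiv), THF, −78 → 0 °C; then sat. aq NH4Cl
Reagents that add atoms: none
Why: The first equivalent of 14 deprotonates the C4 hydroxyl to give 15, whose all-equatorial chair holds the ring bond C3–C4 antiperiplanar to the equatorial C5–O(triflate) bond, so the alkoxide drives a semipinacol 1,2-shift of C3 from C4 to C5 with loss of triflate and C4 leaves the ring as the formyl group of 16. The closest known reaction types are the base- or hydride-induced contraction of pyranoside sulfonates bearing a vicinal trans hydroxyl to formyl-branched furanosides, and the Grignard-induced contraction of trans-2-halocyclohexanol magnesium alkoxides to cyclopentyl carbinols. The oxolane is not closed by an exo or endo cyclisation; it arises by ring contraction (six to five) through the migration, which forms the oxane C3–C5 bond. The new ring stereocentre (oxane C5, oxolane C3) is set by stereospecific inversion at the triflate carbon while the migrating C3 keeps its configuration, which places formyl cis to methyl and trans to aryl. The carbinol centre is then set by Felkin–Anh addition of a second equivalent of 14 to 16, with the methyl-bearing ring carbon as the large group, and a magnesium chelate between the formyl and ring oxygen atoms would expose the same face, so both models predict R. The step needs C3 migration rather than epoxide closure, elimination, hydride shift or attack of 14 on the sulfonate: the equatorial leaving group has no antiperiplanar hydrogen or alkoxide, epoxide closure would need the all-axial chair, only the C3–C4 bond has an alkoxide donor behind it, and capture of 16 as it forms keeps the epimerisable cis formyl centre away from base.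

**Compound list**

1 | veratraldehyde (3,4-dimethoxybenzaldehyde) | COc1ccc(C=O)cc1OC | starting material
2 | (E)-1-methoxy-3-(trimethylsilyloxy)buta-1,3-diene | CO/C=C/C(=C)O[Si](C)(C)C | starting material
3 | (S,E)-5-(3,4-dimethoxyphenyl)-1-methoxy-5-(trimethylsilyloxy)pent-1-en-3-one (silyl aldol adduct) | COc1ccc([C@H](CC(=O)/C=C/OC)O[Si](C)(C)C)cc1OC | intermediate
4 | (S)-2-(3,4-dimethoxyphenyl)-2,3-dihydro-4H-pyran-4-one | COc1ccc([C@H]2OC=CC(=O)C2)cc1OC | intermediate
5 | lithium C3 enolate of 4, lithium (S)-2-(3,4-dimethoxyphenyl)-2H-pyran-4-olate | COc1ccc([C@H]2OC=CC(O[Li])=C2)cc1OC | intermediate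
6 | (2S,3R)-2-(3,4-dimethoxyphenyl)-3-methyl-2,3-dihydro-4H-pyran-4-one (2,3-trans) | COc1ccc([C@H]2OC=CC(=O)[C@@H]2C)cc1OC | intermediate
7 | (2S,3S,4R)-2-(3,4-dimethoxyphenyl)-3-methyl-3,4-dihydro-2H-pyran-4-ol (2,3-trans, 3,4-trans) | COc1ccc([C@H]2OC=C[C@@H](O)[C@@H]2C)cc1OC | intermediate
8 | (2S,3R,4R)-4-(tert-butyldimethylsilyloxy)-2-(3,4-dimethoxyphenyl)-3-methyl-3,4-dihydro-2H-pyran | COc1ccc([C@H]2OC=C[C@@H](O[Si](C)(C)C(C)(C)C)[C@@H]2C)cc1OC | intermediate
9 | C5 alkylborane of 8 (monoalkylborane drawn; boron equatorial, trans to the C4 silyloxy group) | COc1ccc([C@H]2OC[C@H](B)[C@@H](O[Si](C)(C)C(C)(C)C)[C@@H]2C)cc1OC | intermediate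
10 | (2S,3R,4S,5S)-4-(tert-butyldimethylsilyloxy)-2-(3,4-dimethoxyphenyl)-3-methyloxan-5-ol (all-equatorial) | COc1ccc([C@H]2OC[C@H](O)[C@@H](O[Si](C)(C)C(C)(C)C)[C@@H]2C)cc1OC | intermediate
11 | (2S,3R,4S,5S)-4-(tert-butyldimethylsilyloxy)-2-(3,4-dimethoxyphenyl)-3-methyloxan-5-yl trifluoromethanesulfonate | COc1ccc([C@H]2OC[C@H](OS(=O)(=O)C(F)(F)F)[C@@H](O[Si](C)(C)C(C)(C)C)[C@@H]2C)cc1OC | intermediate
12 | (2S,3S,4S,5S)-2-(3,4-dimethoxyphenyl)-4-hydroxy-3-methyloxan-5-yl trifluoromethanesulfonate (all-equatorial hydroxy triflate) | COc1ccc([C@H]2OC[C@H](OS(=O)(=O)C(F)(F)F)[C@@H](O)[C@@H]2C)cc1OC | intermediate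
13 | 4-bromoveratrole (4-bromo-1,2-dimethoxybenzene) | COc1ccc(Br)cc1OC | starting material
14 | 3,4-dimethoxyphenylmagnesium bromide | COc1ccc([Mg]Br)cc1OC | intermediate
15 | bromomagnesium C4 alkoxide of 12 | COc1ccc([C@H]2OC[C@H](OS(=O)(=O)C(F)(F)F)[C@@H](O[Mg]Br)[C@@H]2C)cc1OC | intermediate
16 | (3R,4S,5S)-5-(3,4-dimethoxyphenyl)-4-methyloxolane-3-carbaldehyde (4,5-trans, 3,4-cis) | COc1ccc([C@H]2OC[C@H](C=O)[C@@H]2C)cc1OC | intermediate
17 | bromomagnesium alkoxide of 18 | COc1ccc([C@H]2OC[C@H]([C@@H](O[Mg]Br)c3ccc(OC)c(OC)c3)[C@@H]2C)cc1OC | intermediate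
18 | (R)-(3,4-dimethoxyphenyl)[(3R,4S,5S)-5-(3,4-dimethoxyphenyl)-4-methyloxolan-3-yl]methanol | COc1ccc([C@H]2OC[C@H]([C@@H](O)c3ccc(OC)c(OC)c3)[C@@H]2C)cc1OC | target

**Count and risks**

Total steps: 9. Longest linear sequence: 8 (steps 1–7 and 9); step 8 is a one-step side branch.

Steps most likely to fail:

1. Step 9. The magnesium alkoxide may rearrange too slowly, so that the Grignard reagent attacks the sulfonate or the freed aldehyde epimerises before capture; facial control in the addition may also be weak. Fallback: separate the shift from the carbon–carbon bond formation by the hydride variant of the contraction. Setting out from 12, LiEt3BH in THF (−78 → 0 °C) deprotonates the hydroxyl, the lithium alkoxide undergoes the same shift, and the aldehyde is reduced as it forms to [(3S,4S,5S)-5-(3,4-dimethoxyphenyl)-4-methyloxolan-3-yl]methanol F1. Oxidation with Dess–Martin periodinane (NaHCO3, CH2Cl2, 0 °C) should then give 16 free of base, where the route is rejoined by adding 14 at −78 °C as in the second half of step 9.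

2. Step 7. The triflate may be lost by solvolysis, the shift may start under acid while the silyl ether is being cleaved, or cleavage next to the electron-poor triflate may be too slow. Fallback: work without a protecting group. Setting out from 7, hydroboration–oxidation of the free glycal alcohol (BH3·THF in excess; NaBO3·4H2O) should give (2S,3S,4S,5S)-2-(3,4-dimethoxyphenyl)-3-methyloxane-4,5-diol F2. Monotriflation at −40 °C (Tf2O, 1.0 equiv, pyridine, CH2Cl2) should favour the C5 hydroxyl, flanked by CH2, over the C4 hydroxyl next to the methyl-bearing carbon, and so returns to the route at 12.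

3. Step 2. The enolate may open by β-elimination of the ring oxygen (which would also erase the C2 stereocentre), double methylation may occur, or trans selectivity may be incomplete. Fallback: bring the methyl group in with the diene. Commercial pent-1-yn-3-ol (CCC(O)C#C) is oxidised (MnO2, CH2Cl2) to pent-1-yn-3-one F3, methanol is added (cat. DABCO) to give (E)-1-methoxypent-1-en-3-one F4, and silylation (Me3SiCl, Et3N, ZnCl2) gives (1E,3Z)-1-methoxy-3-(trimethylsilyloxy)penta-1,3-diene F5. Setting out from 1, an anti-selective catalytic asymmetric Mukaiyama aldol addition of F5 (chiral tetravalent zirconium catalyst from Zr(OtBu)4 and a 3,3'-diiodo-BINOL) should give (4R,5S,E)-5-(3,4-dimethoxyphenyl)-1-methoxy-4-methyl-5-(trimethylsilyloxy)pent-1-en-3-one F6, which TFA closes to the trans pyranone, returning to the route at 6.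

**Further compounds**

F1 | step 9 | [(3S,4S,5S)-5-(3,4-dimethoxyphenyl)-4-methyloxolan-3-yl]methanol | COc1ccc([C@H]2OC[C@H](CO)[C@@H]2C)cc1OC
F2 | step 7 | (2S,3S,4S,5S)-2-(3,4-dimethoxyphenyl)-3-methyloxane-4,5-diol | COc1ccc([C@H]2OC[C@H](O)[C@@H](O)[C@@H]2C)cc1OC
F3 | step 2 | pent-1-yn-3-one | CCC(=O)C#C
F4 | step 2 | (E)-1-methoxypent-1-en-3-one | CCC(=O)/C=C/OC
F5 | step 2 | (1E,3Z)-1-methoxy-3-(trimethylsilyloxy)penta-1,3-diene | C/C=C(O[Si](C)(C)C)/C=C/OC
F6 | step 2 | (4R,5S,E)-5-(3,4-dimethoxyphenyl)-1-methoxy-4-methyl-5-(trimethylsilyloxy)pent-1-en-3-one | COc1ccc([C@H]([C@@H](C)C(=O)/C=C/OC)O[Si](C)(C)C)cc1OC
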